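**Retrosynthetic overview**

1. The strategy rests on the B-ring array C3'(OH)–C4'(O)–C5'(C). O4' is the pyran oxygen bonded to C(CH3)2 and C5' carries the pyran CH=CH, so the 2,2-dimethyl-2H-pyran is the electrocyclised ortho-quinone methide tautomer of a 5'-prenyl-3',4'-ortho-quinone. The O4'–C(CH3)2 bond is therefore cut back to the 5'-prenyl catechol 16, capped as acetates at O3 and O7.
2. The 8-(1,1-dimethylallyl) group comes from a [3,3] shift of a 7-O-prenyl ether (12 to 13). The two hydroxyls this leaves free (O3, O7) are acetylated, and the MOM groups at O5, O3' and O4' are then removed to expose the catechol.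
3. The pyranone C ring comes from Algar–Flynn–Oyamada closure of chalcone 11, made by Claisen–Schmidt union of acetophenone 4 (A ring) and aldehyde 10 (B ring).
4. Aldehyde 10 comes from 3,4-dihydroxybenzaldehyde through its 4-O-(1,1-dimethylallyl) ether and a Claisen shift to C5. Acetophenone 4 comes from 2,4,6-trihydroxyacetophenone by 4-O-prenylation and mono-MOM protection.
5. Ring order: A and B rings are bought, the C ring is closed in step 8, the chromene pyran ring in step 12, and the acetates are removed last.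

Key step: step 12

Remark: Broussonol A has no stereocentre and is achiral, so no stereocontrol is needed; the working potential of step 12 is to be read from a voltammogram of 16.

**Route**

Step 1
Reactants: 1 2,4,6-trihydroxyacetophenone; 2 prenyl bromide
Product: 3 1-[2,6-dihydroxy-4-(3-methylbut-2-enyloxy)phenyl]ethanone
Conditions: K2CO3 (1.1 equiv), acetone, reflux
Reagents that add atoms: none
Why: Williamson etherification in which 4-OH, the only hydroxyl not hydrogen-bonded to the acetyl group and the most acidic one, should be alkylated selectively, dry aprotic conditions disfavouring C-prenylation.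

Step 2
Reactants: 3 1-[2,6-dihydroxy-4-(3-methylbut-2-enyloxy)phenyl]ethanone
Product: 4 1-[2-hydroxy-6-(methoxymethoxy)-4-(3-methylbut-2-enyloxy)phenyl]ethanone
Conditions: MOMCl (1.1 equiv), i-Pr2NEt, CH2Cl2, 0 °C
Reagents that add atoms: chloromethyl methyl ether, COCCl
Why: MOM etherification of one of two symmetry-equivalent hydroxyls, after which the remaining one is locked in a strong hydrogen bond to the ketone and should resist a second alkylation.

Step 3
Reactants: 5 3,4-dihydroxybenzaldehyde; 6 3-chloro-3-methylbut-1-yne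
Product: 7 3-hydroxy-4-(2-methylbut-3-yn-2-yloxy)benzaldehyde
Conditions: K2CO3 (1.1 equiv), KI, CuI (cat.), acetone, 55 °C
Reagents that add atoms: none
Why: Copper-assisted O-propargylation (Williamson type) of the 4-phenoxide, which is para to the formyl group and far more acidic than 3-OH, so one equivalent of base should place the tertiary ether on O4.

Step 4
Reactants: 7 3-hydroxy-4-(2-methylbut-3-yn-2-yloxy)benzaldehyde
Product: 8 3-hydroxy-4-(2-methylbut-3-en-2-yloxy)benzaldehyde
Conditions: H2 (1 atm), Lindlar catalyst, quinoline, EtOAc, rt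
Reagents that add atoms: none
Why: Lindlar semihydrogenation should stop at the terminal alkene and leave the aldehyde and the aryl ether untouched.

Step 5
Reactants: 8 3-hydroxy-4-(2-methylbut-3-en-2-yloxy)benzaldehyde
Product: 9 3,4-dihydroxy-5-(3-methylbut-2-enyl)benzaldehyde
Conditions: o-xylene, 130 °C, Ar
Reagents that add atoms: none
Why: Aromatic Claisen rearrangement of the 1,1-dimethylallyl aryl ether, which delivers the allyl terminus to C5, the only free position ortho to O4, and so gives the linear prenyl group after tautomerisation.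

Step 6
Reactants: 9 3,4-dihydroxy-5-(3-methylbut-2-enyl)benzaldehyde
Product: 10 3,4-bis(methoxymethoxy)-5-(3-methylbut-2-enyl)benzaldehyde
Conditions: MOMCl (3 equiv), i-Pr2NEt, DMAP (cat.), CH2Cl2, 0 °C to rt
Reagents that add atoms: chloromethyl methyl ether, COCCl
Why: Double MOM etherification of the catechol, which makes the B-ring unit stable to the basic aldol and peroxide steps and to the later thermal rearrangement.

Step 7
Reactants: 4 1-[2-hydroxy-6-(methoxymethoxy)-4-(3-methylbut-2-enyloxy)phenyl]ethanone; 10 3,4-bis(methoxymethoxy)-5-(3-methylbut-2-enyl)benzaldehyde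
Product: 11 (E)-1-[2-hydroxy-6-(methoxymethoxy)-4-(3-methylbut-2-enyloxy)phenyl]-3-[3,4-bis(methoxymethoxy)-5-(3-methylbut-2-enyl)phenyl]prop-2-en-1-one
Conditions: KOH (50% aq.), EtOH, rt
Reagents that add atoms: none
Why: Claisen–Schmidt condensation of the methyl ketone enolate with the non-enolisable aldehyde, E1cB dehydration giving the E-chalcone while MOM and prenyl groups are stable to base.

Step 8
Reactants: 11 (E)-1-[2-hydroxy-6-(methoxymethoxy)-4-(3-methylbut-2-enyloxy)phenyl]-3-[3,4-bis(methoxymethoxy)-5-(3-methylbut-2-enyl)phenyl]prop-2-en-1-one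
Product: 12 3-hydroxy-5-(methoxymethoxy)-7-(3-methylbut-2-enyloxy)-2-[3,4-bis(methoxymethoxy)-5-(3-methylbut-2-enyl)phenyl]chromen-4-one
Conditions: 30% H2O2, aq. NaOH, MeOH–THF, 0 °C to rt
Reagents that add atoms: hydrogen peroxide, OO
Why: Algar–Flynn–Oyamada reaction, in which alkaline peroxide turns the 2'-hydroxychalcone into the 3-hydroxyflavone by six-membered oxa-Michael closure, oxygenation at C3 and dehydrogenation, a reaction established for 6'-MOM-oxy chalcones and one in which the nucleophilic hydroperoxide does not attack the isolated prenyl alkenes.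

Step 9
Reactants: 12 3-hydroxy-5-(methoxymethoxy)-7-(3-methylbut-2-enyloxy)-2-[3,4-bis(methoxymethoxy)-5-(3-methylbut-2-enyl)phenyl]chromen-4-one
Product: 13 3,7-dihydroxy-5-(methoxymethoxy)-8-(2-methylbut-3-en-2-yl)-2-[3,4-bis(methoxymethoxy)-5-(3-methylbut-2-enyl)phenyl]chromen-4-one
Conditions: PhNEt2, 190 °C, Ar (sealed tube)
Reagents that add atoms: none
Why: Aromatic Claisen rearrangement of the 7-O-prenyl ether, which inverts the allyl unit to the 1,1-dimethylallyl group and should go to C8 because of the C7–C8 bond fixation of the chromone and the shielding of C6 by the 5-MOM-oxy group, the para position C4a being blocked.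

Step 10
Reactants: 13 3,7-dihydroxy-5-(methoxymethoxy)-8-(2-methylbut-3-en-2-yl)-2-[3,4-bis(methoxymethoxy)-5-(3-methylbut-2-enyl)phenyl]chromen-4-one
Product: 14 3,7-diacetoxy-5-(methoxymethoxy)-8-(2-methylbut-3-en-2-yl)-2-[3,4-bis(methoxymethoxy)-5-(3-methylbut-2-enyl)phenyl]chromen-4-one
Conditions: Ac2O, pyridine, DMAP (cat.), rt
Reagents that add atoms: acetic anhydride, CC(=O)OC(C)=O
Why: DMAP-catalysed acylation of the only two free hydroxyls, which caps O3 and O7 as acetates that are inert at the anode and are removed last by mild aminolysis.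

Step 11
Reactants: 14 3,7-diacetoxy-5-(methoxymethoxy)-8-(2-methylbut-3-en-2-yl)-2-[3,4-bis(methoxymethoxy)-5-(3-methylbut-2-enyl)phenyl]chromen-4-one
Product: 16 3,7-diacetoxy-5-hydroxy-8-(2-methylbut-3-en-2-yl)-2-[3,4-dihydroxy-5-(3-methylbut-2-enyl)phenyl]chromen-4-one, via tris(trimethylsilyl) ether 15 (not isolated)
Conditions: TMSOTf (7 equiv), 2,2'-bipyridyl (10 equiv), MeCN, 0 °C to rt; then H2O, rt
Reagents that add atoms: trimethylsilyl trifluoromethanesulfonate, C[Si](C)(C)OS(=O)(=O)C(F)(F)F (its silyl groups are carried only by 15)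
Why: Silyl triflate/2,2'-bipyridyl cleavage of aromatic MOM ethers, in which each aryl oxygen is silylated while the methoxymethyl group passes to bipyridyl, so that no Brønsted acid meets the prenyl alkene, the catechol or the acetates before water hydrolyses the labile aryl silyl ethers.

Step 12
Reactants: 16 3,7-diacetoxy-5-hydroxy-8-(2-methylbut-3-en-2-yl)-2-[3,4-dihydroxy-5-(3-methylbut-2-enyl)phenyl]chromen-4-one
Product: 19 3,7-diacetoxy-5-hydroxy-2-(8-hydroxy-2,2-dimethyl-2H-chromen-6-yl)-8-(2-methylbut-3-en-2-yl)chromen-4-one, via ortho-quinone 17 (not isolated), via quinone methide 18 (not isolated)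
Conditions: undivided cell, graphite anode, Pt cathode, n-Bu4NBF4 (0.1 M), 2,6-lutidine (3 equiv), dry MeCN, 5 mM, rt, Ar; constant potential at the catechol wave, about 2.1 F/mol
Reagents that add atoms: none
Why: Proposed new method: anodic two-electron, two-proton oxidation of the 3',4'-catechol, the most easily oxidised group of 16, should give ortho-quinone 17, which 2,6-lutidine tautomerises by vinylogous enolisation through the benzylic CH2 of the 5'-prenyl group to the 3'-hydroxy ortho-quinone methide 18; its O4'=C4'–C5'=CH–CH=C(CH3)2 unit then closes by a thermal disrotatory oxa-6π electrocyclisation that forms the O4'–C(CH3)2 bond and the six-membered 2H-pyran ring and rearomatises the B ring. The closest known reactions are the oxidative cyclisation of ortho-prenyl phenols and catechols to 2,2-dimethylchromenes with DDQ or silver oxide and the standard anodic conversion of catechols into ortho-quinones; driving the whole sequence at an electrode is the new element. No stereocentre is formed. Site selectivity is fixed by the substrate, since only C5' carries a C–H-bearing substituent and only O4' adjoins it, so one pyran can form and 3'-OH is regenerated. Chemoselectivity rests on potential control, because the product phenol, the hydrogen-bonded 5-OH and the alkenes should oxidise only at higher potential, and on the acetates: the O3 acetate blocks oxidation of the flavonol enol and the tautomerisation of 17 into a C-ring quinone methide that would add nucleophiles at C2, and the O7 acetate keeps the A ring electron-poor. A dry, non-nucleophilic and dilute medium should keep water and unreacted catechol from intercepting 17 before it enolises.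

Step 13
Reactants: 19 3,7-diacetoxy-5-hydroxy-2-(8-hydroxy-2,2-dimethyl-2H-chromen-6-yl)-8-(2-methylbut-3-en-2-yl)chromen-4-one
Product: 20 Broussonol A
Conditions: NH3 (7 M in MeOH), 0 °C to rt, Ar; evaporate
Reagents that add atoms: none
Why: Aminolysis of the enol acetate at O3 and the aryl acetate at O7 by ammonia should release the flavonol under conditions that leave the chromene, both alkenes and the pyranone intact.

**Compound list**

1 | 2,4,6-trihydroxyacetophenone | CC(=O)c1c(O)cc(O)cc1O | starting material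
2 | prenyl bromide (1-bromo-3-methylbut-2-ene) | CC(C)=CCBr | starting material
3 | 1-[2,6-dihydroxy-4-(3-methylbut-2-enyloxy)phenyl]ethanone | CC(=O)c1c(O)cc(OCC=C(C)C)cc1O | intermediate
4 | 1-[2-hydroxy-6-(methoxymethoxy)-4-(3-methylbut-2-enyloxy)phenyl]ethanone | CC(=O)c1c(O)cc(OCC=C(C)C)cc1OCOC | intermediate
5 | 3,4-dihydroxybenzaldehyde | O=Cc1ccc(O)c(O)c1 | starting material
6 | 3-chloro-3-methylbut-1-yne | C#CC(C)(C)Cl | starting material
7 | 3-hydroxy-4-(2-methylbut-3-yn-2-yloxy)benzaldehyde | C#CC(C)(C)Oc1ccc(C=O)cc1O | intermediate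
8 | 3-hydroxy-4-(2-methylbut-3-en-2-yloxy)benzaldehyde | C=CC(C)(C)Oc1ccc(C=O)cc1O | intermediate
9 | 3,4-dihydroxy-5-(3-methylbut-2-enyl)benzaldehyde | CC(C)=CCc1cc(C=O)cc(O)c1O | intermediate
10 | 3,4-bis(methoxymethoxy)-5-(3-methylbut-2-enyl)benzaldehyde | CC(C)=CCc1cc(C=O)cc(OCOC)c1OCOC | intermediate
11 | (E)-1-[2-hydroxy-6-(methoxymethoxy)-4-(3-methylbut-2-enyloxy)phenyl]-3-[3,4-bis(methoxymethoxy)-5-(3-methylbut-2-enyl)phenyl]prop-2-en-1-one | COCOc1cc(OCC=C(C)C)cc(O)c1C(=O)/C=C/c1cc(CC=C(C)C)c(OCOC)c(OCOC)c1 | intermediate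
12 | 3-hydroxy-5-(methoxymethoxy)-7-(3-methylbut-2-enyloxy)-2-[3,4-bis(methoxymethoxy)-5-(3-methylbut-2-enyl)phenyl]chromen-4-one | COCOc1cc(OCC=C(C)C)cc2oc(-c3cc(CC=C(C)C)c(OCOC)c(OCOC)c3)c(O)c(=O)c12 | intermediate
13 | 3,7-dihydroxy-5-(methoxymethoxy)-8-(2-methylbut-3-en-2-yl)-2-[3,4-bis(methoxymethoxy)-5-(3-methylbut-2-enyl)phenyl]chromen-4-one | C=CC(C)(C)c1c(O)cc(OCOC)c2c(=O)c(O)c(-c3cc(CC=C(C)C)c(OCOC)c(OCOC)c3)oc12 | intermediate
14 | 3,7-diacetoxy-5-(methoxymethoxy)-8-(2-methylbut-3-en-2-yl)-2-[3,4-bis(methoxymethoxy)-5-(3-methylbut-2-enyl)phenyl]chromen-4-one | C=CC(C)(C)c1c(OC(C)=O)cc(OCOC)c2c(=O)c(OC(C)=O)c(-c3cc(CC=C(C)C)c(OCOC)c(OCOC)c3)oc12 | intermediate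
15 | 3,7-diacetoxy-5-(trimethylsilyloxy)-8-(2-methylbut-3-en-2-yl)-2-[3,4-bis(trimethylsilyloxy)-5-(3-methylbut-2-enyl)phenyl]chromen-4-one (not isolated) | C=CC(C)(C)c1c(OC(C)=O)cc(O[Si](C)(C)C)c2c(=O)c(OC(C)=O)c(-c3cc(CC=C(C)C)c(O[Si](C)(C)C)c(O[Si](C)(C)C)c3)oc12 | intermediate
16 | 3,7-diacetoxy-5-hydroxy-8-(2-methylbut-3-en-2-yl)-2-[3,4-dihydroxy-5-(3-methylbut-2-enyl)phenyl]chromen-4-one | C=CC(C)(C)c1c(OC(C)=O)cc(O)c2c(=O)c(OC(C)=O)c(-c3cc(O)c(O)c(CC=C(C)C)c3)oc12 | intermediate
17 | 3,7-diacetoxy-5-hydroxy-8-(2-methylbut-3-en-2-yl)-2-[5-(3-methylbut-2-enyl)-3,4-dioxocyclohexa-1,5-dien-1-yl]chromen-4-one (ortho-quinone, not isolated) | C=CC(C)(C)c1c(OC(C)=O)cc(O)c2c(=O)c(OC(C)=O)c(C3=CC(=O)C(=O)C(CC=C(C)C)=C3)oc12 | intermediate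
18 | 3,7-diacetoxy-5-hydroxy-8-(2-methylbut-3-en-2-yl)-2-[5-hydroxy-3-(3-methylbut-2-enylidene)-4-oxocyclohexa-1,5-dien-1-yl]chromen-4-one (quinone methide, the vinyl group syn to the C4' carbonyl, not isolated) | C=CC(C)(C)c1c(OC(C)=O)cc(O)c2c(=O)c(OC(C)=O)c(C3=C/C(=C/C=C(C)C)C(=O)C(O)=C3)oc12 | intermediate
19 | 3,7-diacetoxy-5-hydroxy-2-(8-hydroxy-2,2-dimethyl-2H-chromen-6-yl)-8-(2-methylbut-3-en-2-yl)chromen-4-one (3,7-di-O-acetyl-Broussonol A) | C=CC(C)(C)c1c(OC(C)=O)cc(O)c2c(=O)c(OC(C)=O)c(-c3cc(O)c4c(c3)C=CC(C)(C)O4)oc12 | intermediate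
20 | Broussonol A, 3,5,7-trihydroxy-2-(8-hydroxy-2,2-dimethyl-2H-chromen-6-yl)-8-(2-methylbut-3-en-2-yl)chromen-4-one | C=CC(C)(C)c1c(O)cc(O)c2c(=O)c(O)c(-c3cc(O)c4c(c3)C=CC(C)(C)O4)oc12 | target

**Step count**

Total: 13 steps. Longest linear sequence: 11 steps (steps 3 to 13, from 3,4-dihydroxybenzaldehyde).

**Steps most likely to fail**

Step 12 (the proposed anodic closure). The ortho-quinone may be consumed by coupling with unoxidised catechol or by traces of water, with filming of the anode, faster than it enolises to the quinone methide. The product phenol may also be oxidised further if the potential drifts. The fallback builds the chromene by the thermal rearrangement of an aryl propargyl ether before the flavonol is assembled; it sets out from 7 and comes back at 19. Heating 7 in PhNEt2 at 190 °C (propargyl Claisen shift, 1,5-hydrogen shift, oxa-6π closure) should give 8-hydroxy-2,2-dimethyl-2H-chromene-6-carbaldehyde F1. MOMCl/i-Pr2NEt would then give 8-(methoxymethoxy)-2,2-dimethyl-2H-chromene-6-carbaldehyde F2. Claisen–Schmidt condensation with 4 would give the chromenyl chalcone F3, and alkaline H2O2 the chromenyl flavonol F4. Claisen rearrangement in PhNEt2 would give the 8-(1,1-dimethylallyl)-3,7-diol F5, and Ac2O/pyridine/DMAP the diacetate F6. TMSOTf/2,2'-bipyridyl, through the bis(trimethylsilyl) ether F7, then water would return 19.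

Step 9 (Claisen shift to C8). The allyl group may migrate to C6 in competition with C8, and at 190 °C the liberated 7-phenol may react further with the neighbouring allyl group (abnormal Claisen rearrangement, ring closure to a dihydrofuran). The fallback moves the rearrangement to the acetophenone, where both positions ortho to O4 are equivalent; it sets out from 3 and comes back at 13. Heating 3 in PhNEt2 at 180 °C should give 1-[2,4,6-trihydroxy-3-(2-methylbut-3-en-2-yl)phenyl]ethanone F8. Allyl bromide/K2CO3 would alkylate the non-chelated 4-OH to the 4-O-allyl ether F9. MOMCl/i-Pr2NEt would cap the less hindered chelated hydroxyl to give the 6-MOM ether F10, so the free phenol is the one flanked by the 1,1-dimethylallyl group and that group must end at C8. Condensation with 10 would give the chalcone F11, alkaline H2O2 the 7-O-allyl flavonol F12, and Pd(PPh3)4/morpholine would remove the allyl group to return 13.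

Step 8 (Algar–Flynn–Oyamada). With a 6'-alkoxy group the phenoxide may close in the five-membered sense onto Cα of an intermediate epoxide and lead to an aurone, or the oxidation may stall at the dihydroflavonol. The fallback separates ring closure from C3 oxygenation; it sets out from 11 and comes back at 12. Oxa-Michael closure (NaOAc, EtOH, reflux) should give the racemic flavanone F13. Enolate hydroxylation (LiHMDS, THF, −78 °C, then 2-(phenylsulfonyl)-3-phenyloxaziridine) would give the racemic 3-hydroxyflavanone F14. Dess–Martin oxidation of the C3 carbinol would give the chromane-3,4-dione F15, which enolises to 12.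

**Further compounds**

F1 | step 12 | 8-hydroxy-2,2-dimethyl-2H-chromene-6-carbaldehyde | CC1(C)C=Cc2cc(C=O)cc(O)c2O1
F2 | step 12 | 8-(methoxymethoxy)-2,2-dimethyl-2H-chromene-6-carbaldehyde | COCOc1cc(C=O)cc2C=CC(C)(C)Oc12
F3 | step 12 | (E)-1-[2-hydroxy-6-(methoxymethoxy)-4-(3-methylbut-2-enyloxy)phenyl]-3-[8-(methoxymethoxy)-2,2-dimethyl-2H-chromen-6-yl]prop-2-en-1-one | COCOc1cc(OCC=C(C)C)cc(O)c1C(=O)/C=C/c1cc(OCOC)c2OC(C)(C)C=Cc2c1
F4 | step 12 | 3-hydroxy-5-(methoxymethoxy)-7-(3-methylbut-2-enyloxy)-2-[8-(methoxymethoxy)-2,2-dimethyl-2H-chromen-6-yl]chromen-4-one | COCOc1cc(OCC=C(C)C)cc2oc(-c3cc(OCOC)c4OC(C)(C)C=Cc4c3)c(O)c(=O)c12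
F5 | step 12 | 3,7-dihydroxy-5-(methoxymethoxy)-8-(2-methylbut-3-en-2-yl)-2-[8-(methoxymethoxy)-2,2-dimethyl-2H-chromen-6-yl]chromen-4-one | C=CC(C)(C)c1c(O)cc(OCOC)c2c(=O)c(O)c(-c3cc(OCOC)c4OC(C)(C)C=Cc4c3)oc12
F6 | step 12 | 3,7-diacetoxy-5-(methoxymethoxy)-8-(2-methylbut-3-en-2-yl)-2-[8-(methoxymethoxy)-2,2-dimethyl-2H-chromen-6-yl]chromen-4-one | C=CC(C)(C)c1c(OC(C)=O)cc(OCOC)c2c(=O)c(OC(C)=O)c(-c3cc(OCOC)c4OC(C)(C)C=Cc4c3)oc12
F7 | step 12 | 3,7-diacetoxy-5-(trimethylsilyloxy)-8-(2-methylbut-3-en-2-yl)-2-[8-(trimethylsilyloxy)-2,2-dimethyl-2H-chromen-6-yl]chromen-4-one | C=CC(C)(C)c1c(OC(C)=O)cc(O[Si](C)(C)C)c2c(=O)c(OC(C)=O)c(-c3cc(O[Si](C)(C)C)c4OC(C)(C)C=Cc4c3)oc12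
F8 | step 9 | 1-[2,4,6-trihydroxy-3-(2-methylbut-3-en-2-yl)phenyl]ethanone | CC(=O)c1c(O)cc(O)c(C(C)(C)C=C)c1O
F9 | step 9 | 1-[4-(allyloxy)-2,6-dihydroxy-3-(2-methylbut-3-en-2-yl)phenyl]ethanone | CC(=O)c1c(O)cc(OCC=C)c(C(C)(C)C=C)c1O
F10 | step 9 | 1-[4-(allyloxy)-2-hydroxy-6-(methoxymethoxy)-3-(2-methylbut-3-en-2-yl)phenyl]ethanone | CC(=O)c1c(OCOC)cc(OCC=C)c(C(C)(C)C=C)c1O
F11 | step 9 | (E)-1-[4-(allyloxy)-2-hydroxy-6-(methoxymethoxy)-3-(2-methylbut-3-en-2-yl)phenyl]-3-[3,4-bis(methoxymethoxy)-5-(3-methylbut-2-enyl)phenyl]prop-2-en-1-one | COCOc1cc(OCC=C)c(C(C)(C)C=C)c(O)c1C(=O)/C=C/c1cc(CC=C(C)C)c(OCOC)c(OCOC)c1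
F12 | step 9 | 7-(allyloxy)-3-hydroxy-5-(methoxymethoxy)-8-(2-methylbut-3-en-2-yl)-2-[3,4-bis(methoxymethoxy)-5-(3-methylbut-2-enyl)phenyl]chromen-4-one | C=CCOc1cc(OCOC)c2c(=O)c(O)c(-c3cc(CC=C(C)C)c(OCOC)c(OCOC)c3)oc2c1C(C)(C)C=C
F13 | step 8 | 5-(methoxymethoxy)-7-(3-methylbut-2-enyloxy)-2-[3,4-bis(methoxymethoxy)-5-(3-methylbut-2-enyl)phenyl]chroman-4-one (racemic) | COCOc1cc(OCC=C(C)C)cc2OC(c3cc(CC=C(C)C)c(OCOC)c(OCOC)c3)CC(=O)c12
F14 | step 8 | 3-hydroxy-5-(methoxymethoxy)-7-(3-methylbut-2-enyloxy)-2-[3,4-bis(methoxymethoxy)-5-(3-methylbut-2-enyl)phenyl]chroman-4-one (racemic, both stereocentres lost in the next step) | COCOc1cc(OCC=C(C)C)cc2OC(c3cc(CC=C(C)C)c(OCOC)c(OCOC)c3)C(O)C(=O)c12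
F15 | step 8 | 5-(methoxymethoxy)-7-(3-methylbut-2-enyloxy)-2-[3,4-bis(methoxymethoxy)-5-(3-methylbut-2-enyl)phenyl]chromane-3,4-dione (racemic keto tautomer of 12) | COCOc1cc(OCC=C(C)C)cc2OC(c3cc(CC=C(C)C)c(OCOC)c(OCOC)c3)C(=O)C(=O)c12
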